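**Plan**

The target is an achiral 17-membered bis(bibenzyl): ring C (catechol) –O– ring A (para-phenylene) –CH2CH2– ring B (3-hydroxy-2-aryloxyphenyl) –O– ring D (ortho-phenylene) –CH2CH2– ring C.
Retrosynthetic cuts, in order: the three O–CH3 bonds; the CH2–CH2 bond between rings A and B (carbonyl coupling); the ring D–O–ring B ether bond (SNAr); two C–C bonds of ring A itself (pyrone cycloaddition); the O–C≡C unit on the ring C oxygen; the CH2–CH2 bond between rings C and D (Wittig).
The enabling feature is ring A, a benzene with only two substituents, para to each other: an aryloxy oxygen on C4 and a benzylic carbon on C1. This is the pattern that C3–C6 of a 2-pyrone-5-carboxylate and the two carbons of an aryloxyacetylene give after loss of CO2.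
Forward: rings C and D are joined as a bibenzyl, the ring C phenol is turned into an ethynyl ether, ring A is grown on that oxygen, ring B is attached to the ring D oxygen, and the macrocycle is closed last between the ring A and ring B carbonyl carbons.
Stereochemistry: there is no stereocentre; the alkene geometries from the Wittig and McMurry steps are erased by reduction.

Key step: step 7

Remark: ring D is taken as 1,2-disubstituted, as the SMILES shows, and 3-hydroxy-4,5-dimethoxybenzaldehyde is taken as a purchasable compound.

**Route**

Step 1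
Reactants: 1 2-(benzyloxy)benzaldehyde
Product: 2 [2-(benzyloxy)phenyl]methanol
Conditions: NaBH4, MeOH, 0 °C
Reagents that add atoms: none
Why: Borohydride reduction of an aromatic aldehyde to the benzylic alcohol is fast and leaves the benzyl ether alone.

Step 2
Reactants: 2 [2-(benzyloxy)phenyl]methanol
Product: 3 [2-(benzyloxy)benzyl]triphenylphosphonium bromide
Conditions: PPh3·HBr, MeCN, reflux
Reagents that add atoms: triphenylphosphine hydrobromide, [Br-].[PH+](c1ccccc1)(c1ccccc1)c1ccccc1
Why: Phosphonium salt formation from a benzylic alcohol: protonation and loss of water give an alkoxy-stabilised benzylic electrophile that PPh3 captures, and because the acid is consumed as the salt forms, the aryl benzyl ether should not be cleaved.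

Step 3
Reactants: 3 [2-(benzyloxy)benzyl]triphenylphosphonium bromide; 4 3-hydroxy-4,5-dimethoxybenzaldehyde
Product: 6 5-{2-[2-(benzyloxy)phenyl]ethenyl}-2,3-dimethoxyphenol (E/Z mixture), via benzylic phosphonium ylide 5 (not isolated)
Conditions: KOtBu (2.2 equiv), THF, 0 °C to rt; then 1 M HCl
Reagents that add atoms: none
Why: Wittig olefination with a semi-stabilised benzylic ylide; the second equivalent of base holds the phenol as a phenoxide that is meta to the formyl group and so cannot deactivate it by conjugation, and the E/Z mixture is of no consequence because the alkene is saturated next.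

Step 4
Reactants: 6 5-{2-[2-(benzyloxy)phenyl]ethenyl}-2,3-dimethoxyphenol
Product: 7 5-{2-[2-(benzyloxy)phenyl]ethyl}-2,3-dimethoxyphenol
Conditions: TsNHNH2, NaOAc, DME/H2O, reflux
Reagents that add atoms: none
Why: Diimide reduction: diimide released from the sulfonyl hydrazide transfers two hydrogens to the stilbene in a concerted syn fashion and, unlike hydrogenation over palladium, should leave the benzyl ether in place.

Step 5
Reactants: 7 5-{2-[2-(benzyloxy)phenyl]ethyl}-2,3-dimethoxyphenol
Product: 8 1-{2-[2-(benzyloxy)phenyl]ethyl}-3-{[(E)-1,2-dichloroethenyl]oxy}-4,5-dimethoxybenzene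
Conditions: Cl2C=CHCl, K2CO3, DMF, 70 °C
Reagents that add atoms: trichloroethylene, ClC=C(Cl)Cl
Why: O-Dichlorovinylation of a phenol: the base converts trichloroethylene into dichloroacetylene, to which the phenoxide adds in anti fashion to give the (E)-1,2-dichlorovinyl ether.

Step 6
Reactants: 8 1-{2-[2-(benzyloxy)phenyl]ethyl}-3-{[(E)-1,2-dichloroethenyl]oxy}-4,5-dimethoxybenzene
Product: 11 1-{2-[2-(benzyloxy)phenyl]ethyl}-3-(ethynyloxy)-4,5-dimethoxybenzene, via aryl chloroethynyl ether 9 (not isolated), via lithium aryloxyacetylide 10 (not isolated)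
Conditions: n-BuLi (2.5 equiv), THF, –78 to –40 °C; H2O quench at –78 °C; short basic alumina plug, used the same day
Reagents that add atoms: none
Why: Dichlorovinyl ether route to alkynyl ethers: the first equivalent of n-BuLi effects dehydrochlorination to the chloroalkyne, the second performs lithium–chlorine exchange, and protonation of the acetylide releases the terminal ynol ether, while at –78 °C neither the benzyl ether nor the methoxyarene should be metalated.

Step 7
Reactants: 11 1-{2-[2-(benzyloxy)phenyl]ethyl}-3-(ethynyloxy)-4,5-dimethoxybenzene; 12 methyl coumalate (methyl 2-oxo-2H-pyran-5-carboxylate)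
Product: 14 methyl 4-(5-{2-[2-(benzyloxy)phenyl]ethyl}-2,3-dimethoxyphenoxy)benzoate, via bicyclic lactone cycloadduct 13 (not isolated)
Conditions: 12 (2 equiv), toluene, 100 °C, sealed tube, dark
Reagents that add atoms: none
Why: An inverse-electron-demand [4+2] cycloaddition, with C3–C6 of the electron-poor pyrone as diene and the polarised triple bond of 11 as dienophile, should give the bridged lactone 13, which expels CO2 by a retro-[4+2] step at the same temperature and so gives the benzene directly. The closest known reaction type is the thermal Diels–Alder/decarboxylation of methyl coumalate with electron-rich alkynes and alkenes (ynamines, enol ethers, ketene acetals), which gives para-substituted benzoates. Ring A is closed by an intermolecular (4+2) cycloaddition that makes both new ring C–C bonds in one operation: pyrone C6 to the terminal alkyne carbon and pyrone C3 to the oxygen-bearing alkyne carbon. No stereocentre remains in 14, because the two bridgehead centres of 13 become arene carbons when CO2 leaves. The step needs para regiochemistry, and this should follow from pairing the nucleophilic terminal carbon of the ynol ether with C6, the most electrophilic diene terminus, which is conjugated to both the ester and the lactone carbonyl. An aryl ynol ether has no O-alkyl hydrogen for retro-ene loss to a ketene, and the arenes and the benzyl ether of 11 are inert to the pyrone.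

Step 8
Reactants: 14 methyl 4-(5-{2-[2-(benzyloxy)phenyl]ethyl}-2,3-dimethoxyphenoxy)benzoate
Product: 15 methyl 4-{5-[2-(2-hydroxyphenyl)ethyl]-2,3-dimethoxyphenoxy}benzoate
Conditions: H2 (1 atm), Pd/C, EtOAc/MeOH, rt
Reagents that add atoms: none
Why: Hydrogenolysis of the benzyl aryl ether over palladium on carbon frees the ring D phenol, while the ester, the diaryl ether and the methyl ethers are inert.

Step 9
Reactants: 15 methyl 4-{5-[2-(2-hydroxyphenyl)ethyl]-2,3-dimethoxyphenoxy}benzoate; 16 2-fluoro-3-methoxybenzaldehyde
Product: 17 methyl 4-(5-{2-[2-(2-formyl-6-methoxyphenoxy)phenyl]ethyl}-2,3-dimethoxyphenoxy)benzoate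
Conditions: K2CO3, DMF, 120 °C
Reagents that add atoms: none
Why: Nucleophilic aromatic substitution by addition–elimination: the ortho formyl group stabilises the Meisenheimer intermediate, fluoride is the best leaving group for this mechanism, and the methyl ester is indifferent to anhydrous carbonate.

Step 10
Reactants: 17 methyl 4-(5-{2-[2-(2-formyl-6-methoxyphenoxy)phenyl]ethyl}-2,3-dimethoxyphenoxy)benzoate
Product: 18 {4-[5-(2-{2-[2-(hydroxymethyl)-6-methoxyphenoxy]phenyl}ethyl)-2,3-dimethoxyphenoxy]phenyl}methanol
Conditions: LiAlH4, THF, 0 °C to rt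
Reagents that add atoms: none
Why: Hydride reduction with LiAlH4 brings the ester and the aldehyde to the same benzylic alcohol level without touching the aryl ethers.

Step 11
Reactants: 18 {4-[5-(2-{2-[2-(hydroxymethyl)-6-methoxyphenoxy]phenyl}ethyl)-2,3-dimethoxyphenoxy]phenyl}methanol
Product: 19 2-(2-{2-[3-(4-formylphenoxy)-4,5-dimethoxyphenyl]ethyl}phenoxy)-3-methoxybenzaldehyde
Conditions: MnO2, CH2Cl2, rt
Reagents that add atoms: none
Why: Oxidation of benzylic alcohols with activated MnO2 stops cleanly at the aldehyde and should deliver the dialdehyde.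

Step 12
Reactants: 19 2-(2-{2-[3-(4-formylphenoxy)-4,5-dimethoxyphenyl]ethyl}phenoxy)-3-methoxybenzaldehyde
Product: 20 macrocyclic stilbene: the 17-membered ring C–O–ring A–CH=CH–ring B–O–ring D–CH2CH2–ring C with two OMe on ring C and one OMe on ring B (Z expected, either geometry serves)
Conditions: TiCl4, Zn dust, pyridine, THF, reflux; 19 added slowly by syringe pump (high dilution)
Reagents that add atoms: none
Why: McMurry reductive coupling of the two aryl aldehydes on low-valent titanium forms the ring A–ring B alkene, and slow addition should favour the intramolecular pinacolate and its deoxygenation over oligomer formation.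

Step 13
Reactants: 20 macrocyclic stilbene
Product: 21 tri-O-methyl ether of the target (the saturated 17-membered macrocycle with two OMe on ring C and one OMe on ring B)
Conditions: H2 (1 atm), Pd/C, EtOAc, rt
Reagents that add atoms: none
Why: Catalytic hydrogenation saturates the strained stilbene alkene, and the molecule holds no benzylic C–O bond that could be cleaved.

Step 14
Reactants: 21 tri-O-methyl ether of the target
Product: 22 target CNP0290892.0
Conditions: BBr3, CH2Cl2, –78 °C to rt; H2O
Reagents that add atoms: none
Why: Lewis-acid demethylation with BBr3 cleaves the three O–CH3 bonds by bromide attack at methyl, while the diaryl ether C–O bonds, which have no sp3 carbon to attack, should survive.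

**Compound list**

1 | 2-(benzyloxy)benzaldehyde | O=Cc1ccccc1OCc1ccccc1 | starting material
2 | [2-(benzyloxy)phenyl]methanol | OCc1ccccc1OCc1ccccc1 | intermediate
3 | [2-(benzyloxy)benzyl]triphenylphosphonium bromide | [Br-].c1ccc(cc1)COc1ccccc1C[P+](c1ccccc1)(c1ccccc1)c1ccccc1 | intermediate
4 | 3-hydroxy-4,5-dimethoxybenzaldehyde | COc1cc(C=O)cc(O)c1OC | starting material
5 | [2-(benzyloxy)benzylidene]triphenylphosphorane (ylide, formed in the flask, not isolated) | c1ccc(cc1)COc1ccccc1C=P(c1ccccc1)(c1ccccc1)c1ccccc1 | intermediate
6 | 5-{2-[2-(benzyloxy)phenyl]ethenyl}-2,3-dimethoxyphenol (E/Z mixture, geometry left open) | COc1cc(C=Cc2ccccc2OCc2ccccc2)cc(O)c1OC | intermediate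
7 | 5-{2-[2-(benzyloxy)phenyl]ethyl}-2,3-dimethoxyphenol | COc1cc(CCc2ccccc2OCc2ccccc2)cc(O)c1OC | intermediate
8 | 1-{2-[2-(benzyloxy)phenyl]ethyl}-3-{[(E)-1,2-dichloroethenyl]oxy}-4,5-dimethoxybenzene | Cl/C=C(/Cl)Oc1cc(CCc2ccccc2OCc2ccccc2)cc(OC)c1OC | intermediate
9 | 1-{2-[2-(benzyloxy)phenyl]ethyl}-3-[(chloroethynyl)oxy]-4,5-dimethoxybenzene (formed in the flask, not isolated) | ClC#COc1cc(CCc2ccccc2OCc2ccccc2)cc(OC)c1OC | intermediate
10 | lithium acetylide of 11 (formed in the flask, not isolated) | [Li]C#COc1cc(CCc2ccccc2OCc2ccccc2)cc(OC)c1OC | intermediate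
11 | 1-{2-[2-(benzyloxy)phenyl]ethyl}-3-(ethynyloxy)-4,5-dimethoxybenzene | C#COc1cc(CCc2ccccc2OCc2ccccc2)cc(OC)c1OC | intermediate
12 | methyl coumalate (methyl 2-oxo-2H-pyran-5-carboxylate) | COC(=O)C1=COC(=O)C=C1 | starting material
13 | methyl 5-aryloxy-3-oxo-2-oxabicyclo[2.2.2]octa-5,7-diene-7-carboxylate, aryl = 5-{2-[2-(benzyloxy)phenyl]ethyl}-2,3-dimethoxyphenyl (racemic, formed in the flask, not isolated) | COC(=O)C1=CC2C(=O)OC1C=C2Oc1cc(CCc2ccccc2OCc2ccccc2)cc(OC)c1OC | intermediate
14 | methyl 4-(5-{2-[2-(benzyloxy)phenyl]ethyl}-2,3-dimethoxyphenoxy)benzoate | COC(=O)c1ccc(cc1)Oc1cc(CCc2ccccc2OCc2ccccc2)cc(OC)c1OC | intermediate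
15 | methyl 4-{5-[2-(2-hydroxyphenyl)ethyl]-2,3-dimethoxyphenoxy}benzoate | COC(=O)c1ccc(cc1)Oc1cc(CCc2ccccc2O)cc(OC)c1OC | intermediate
16 | 2-fluoro-3-methoxybenzaldehyde | COc1cccc(C=O)c1F | starting material
17 | methyl 4-(5-{2-[2-(2-formyl-6-methoxyphenoxy)phenyl]ethyl}-2,3-dimethoxyphenoxy)benzoate | COC(=O)c1ccc(cc1)Oc1cc(CCc2ccccc2Oc2c(C=O)cccc2OC)cc(OC)c1OC | intermediate
18 | {4-[5-(2-{2-[2-(hydroxymethyl)-6-methoxyphenoxy]phenyl}ethyl)-2,3-dimethoxyphenoxy]phenyl}methanol | OCc1ccc(cc1)Oc1cc(CCc2ccccc2Oc2c(CO)cccc2OC)cc(OC)c1OC | intermediate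
19 | 2-(2-{2-[3-(4-formylphenoxy)-4,5-dimethoxyphenyl]ethyl}phenoxy)-3-methoxybenzaldehyde | O=Cc1ccc(cc1)Oc1cc(CCc2ccccc2Oc2c(C=O)cccc2OC)cc(OC)c1OC | intermediate
20 | macrocyclic (Z)-stilbene, tri-O-methyl dehydro form of the target | COc1cc2cc(c1OC)Oc1ccc(cc1)/C=C\c1cccc(OC)c1Oc1ccccc1CC2 | intermediate
21 | tri-O-methyl ether of the target | COc1cc2cc(c1OC)Oc1ccc(cc1)CCc1cccc(OC)c1Oc1ccccc1CC2 | intermediate
22 | CNP0290892.0 | Oc1cc2cc(c1O)Oc1ccc(cc1)CCc1cccc(O)c1Oc1ccccc1CC2 | target

**Step count**

Total step count: 14.
Longest linear sequence: 14 steps, from 1 to 22; compounds 4, 12, 16 and trichloroethylene enter as purchased materials.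

**Steps most likely to fail**

Step 7. The terminal ynol ether may oligomerise or hydrate faster than it adds to the pyrone, or the cycloaddition may lose regiocontrol and give the meta benzoate as well. The fallback gives up the cycloaddition and makes the same diaryl ether by nucleophilic aromatic substitution. It sets out from phenol 7, which is heated with methyl 4-fluorobenzoate and K2CO3 in DMSO at about 120 °C, and it comes back to the route at benzoate 14, bypassing steps 5 to 7. This detour makes no compound outside the list (entry F0).

Step 6. The lithiated dichlorovinyl ether may expel the aryloxide and not chloride, or the terminal alkynyl ether may decompose during work-up and concentration. The fallback sets out from 8 and uses the same n-BuLi treatment, but the acetylide 10 is silylated with iPr3SiOTf and not protonated. This should give the triisopropylsilyl-capped ynol ether F1, which can be chromatographed and stored. Treatment of F1 with Bu4NF in THF at –20 °C, immediately before the cycloaddition, comes back to the route at 11.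

Step 12. Intermolecular carbonyl coupling may outrun ring closure, or the titanium pinacolate may fail to deoxygenate. The fallback closes the same alkene by ring-closing metathesis and sets out from dialdehyde 19. Double Wittig methylenation (Ph3PCH3Br, KOtBu, THF) should give the bis-styrene F2. Treatment of F2 with the second-generation Grubbs catalyst RuCl2(=CHPh)(PCy3)(H2IMes) in dilute toluene at 80 °C, with loss of ethylene, comes back to the route at macrocyclic stilbene 20.

**Further compounds**

F0 | step 7 | none | none
F1 | step 6 | 1-{2-[2-(benzyloxy)phenyl]ethyl}-4,5-dimethoxy-3-{[(triisopropylsilyl)ethynyl]oxy}benzene | CC(C)[Si](C(C)C)(C(C)C)C#COc1cc(CCc2ccccc2OCc2ccccc2)cc(OC)c1OC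
F2 | step 12 | 1-{2-[2-(2-ethenyl-6-methoxyphenoxy)phenyl]ethyl}-3-(4-ethenylphenoxy)-4,5-dimethoxybenzene | C=Cc1ccc(cc1)Oc1cc(CCc2ccccc2Oc2c(C=C)cccc2OC)cc(OC)c1OC
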